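All runs stem from a simulated flask for an exercise, and the scatter is random.

I want to know when the flask holds most L and how much L that is, so I look for one scale on which both earlier runs and the flask can be read together.

| flask | J | G | X | remark | time |
|---|---|---|---|---|---|
| larch | 0.025 M | 1.5 equiv | 2 equiv | run made earlier |  |
| cedar | 0.038 M | 1.5 equiv | 2 equiv | run made earlier |  |
| flask | 0.050 M | 1.50 equiv | 2.00 equiv |  | 2.5 h |

- larch (time / h: L / %): 0.0333: 4.8; 0.100: 10.6; 0.250: 11.0; 0.833: 7.6; 2.50: 0.9
- cedar (time / h: L / %): 0.0333: 4.9; 0.100: 9.0; 0.250: 9.7; 0.833: 4.8; 2.50: 0.9

(readings scatter by 1 percentage point)

- time, not beyond 2.5 h, at which the flask holds most L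
- the amount of L, in percent of the J charged, at that time

- the numbers in the tables scatter with a standard deviation of 1 percentage point

1. In a second-order step two molecules meet, so its rate goes with a product of two concentrations. I assume that every step here is of this kind, and that makes a higher concentration simply a faster clock. At fixed equivalents, the percentages then follow one curve (a master curve) against the concentration of J charged, c, multiplied by time.

2. The runs allow a test. At 0.833 h, cedar reads 4.8% and larch 7.6%, so cedar, the more concentrated run, stands lower on the falling side, as a run further along the curve should. This difference is 2.8 points, against a scatter of 1 point in one reading.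

3. Larch reads highest at 0.250 h, with 11.0%, which gives 22.5 M·s as the peak dose, the product of c and the time of the maximum.

4. Dividing by the flask's c, I expect its maximum at 0.125 h, with a height near that larch reading, since the flask has the same equivalents of G and X as larch.

5. The forecast gives 0.16 h and 9.2%, and it reads the early rise differently from me: “L forms at a rate roughly first order in J”.

The flask gives its maximum at 0.130 h, with 11.2% of L.

    J + G → X + L (k = 0.0108 /M/s)
    2 J → Z (k = 0.0279 /M/s)
    L + G → X + D (k = 0.0326 /M/s)

On this flask the peak dose comes to 23.4 M·s. The neighbouring flask, with 0.380 equiv of G, has the same c, so at 2.5 h it has the same product of c and time as this flask, 450 M·s. But its equivalents of G differ, and the single curve was claimed at fixed equivalents. Its best is 6.09%, less than this flask's 11.2%, and at 2.50 h it holds 2.20% of L, more than the 0.149% in this flask.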